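The tertiary α-ketol of the carbocycle C4a–C5–C6–C7–C8–C8a (isochromene numbering) carries the whole route: C7 bears OH and CH3 next to the C8 ketone. That ring is first built one carbon smaller, as a cyclopentenol whose carbinol carbon (future C8) bears an acetyl group. A chelation-controlled α-ketol shift then moves C6 from C8 to the acetyl carbon: in one operation the ring grows to six members, the C8 enone appears and the C8 configuration is relayed to the quaternary C7 carbinol, cis to O6. The precursor comes from (R)-4-silyloxycyclopentenone by hydroxymethylation, enynyl addition, oxidative transposition and acyl-anion addition; enyne epoxidation, pyran closure and orsellinoylation follow.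

Key step: step 7

Remark: atom numbers are those of the 1H-isochromene core of the target (C1, O2, C3, C4, C4a, C5 to C8, C8a) and are kept for the corresponding atoms of the monocyclic precursors; TBS is tert-butyldimethylsilyl.

Step 1
Reactants: 1 (E)-but-2-enal (crotonaldehyde)
Product: 2 (3E)-1,1-dibromopenta-1,3-diene
Conditions: CBr4, PPh3, CH2Cl2, 0 °C
Reagents that add atoms: carbon tetrabromide, BrC(Br)(Br)Br
Why: Corey–Fuchs dibromo-olefination, in which the ylide formed in the flask from CBr4 and PPh3 should convert the aldehyde into the 1,1-dibromoalkene while the E-propenyl unit stays untouched.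

Step 2
Reactants: 3 (R)-4-(TBSO)cyclopent-2-en-1-one
Product: 4 (R)-4-(TBSO)-2-(hydroxymethyl)cyclopent-2-en-1-one
Conditions: aq. HCHO, imidazole (cat.), THF/H2O, rt
Reagents that add atoms: formaldehyde, C=O
Why: Morita–Baylis–Hillman reaction, in which reversible addition of imidazole at the β-carbon gives an enolate that captures formaldehyde at the α-carbon (future C8a) before the catalyst is expelled, so that no stereocentre is formed and the silyloxy carbon (future C6) is not touched.

Step 3
Reactants: 4 (R)-4-(TBSO)-2-(hydroxymethyl)cyclopent-2-en-1-one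
Product: 5 (R)-4-(TBSO)-2-[(TBSO)methyl]cyclopent-2-en-1-one
Conditions: TBSCl, imidazole, CH2Cl2, 0 °C to rt
Reagents that add atoms: tert-butyldimethylsilyl chloride, CC(C)(C)[Si](C)(C)Cl
Why: Standard silyl ether formation on the primary allylic alcohol, needed so that the oxidant of step 5 meets only the tertiary carbinol.

Step 4
Reactants: 2 (3E)-1,1-dibromopenta-1,3-diene; 5 (R)-4-(TBSO)-2-[(TBSO)methyl]cyclopent-2-en-1-one
Product: 7 (1RS,4R)-4-(TBSO)-2-[(TBSO)methyl]-1-[(E)-pent-3-en-1-yn-1-yl]cyclopent-2-en-1-ol, via lithium (E)-pent-3-en-1-yn-1-ide 6 (not isolated)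
Conditions: 2, n-BuLi (2 equiv), THF, −78 °C; then 5, −78 °C; H2O
Reagents that add atoms: none
Why: Second stage of the Corey–Fuchs sequence (bromine–lithium exchange and Fritsch–Buttenberg–Wiechell-type elimination) should give acetylide 6, which adds 1,2 to the enone carbonyl (future C4a); the configuration of the new carbinol carbon is not controlled and does not matter because this carbon becomes sp2 in step 5.

Step 5
Reactants: 7 (1RS,4R)-4-(TBSO)-2-[(TBSO)methyl]-1-[(E)-pent-3-en-1-yn-1-yl]cyclopent-2-en-1-ol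
Product: 8 (R)-5-(TBSO)-2-[(TBSO)methyl]-3-[(E)-pent-3-en-1-yn-1-yl]cyclopent-2-en-1-one
Conditions: pyridinium chlorochromate, 4 Å molecular sieves, CH2Cl2, rt
Reagents that add atoms: pyridinium chlorochromate, [O-][Cr](=O)(=O)Cl.c1cc[nH+]cc1
Why: Babler–Dauben oxidative 1,3-transposition, in which the tertiary allylic chromate ester should rearrange to the alkene terminus (future C8) and be oxidised there, giving the C8 ketone and the C8a=C4a enyne and leaving the silyloxy stereocentre (future C6, R) unchanged α to the new carbonyl.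

Step 6
Reactants: 8 (R)-5-(TBSO)-2-[(TBSO)methyl]-3-[(E)-pent-3-en-1-yn-1-yl]cyclopent-2-en-1-one
Product: 10 1-[(1S,5R)-5-(TBSO)-2-[(TBSO)methyl]-1-hydroxy-3-[(E)-pent-3-en-1-yn-1-yl]cyclopent-2-en-1-yl]ethan-1-one, via enol ether adduct 9 (not isolated)
Conditions: ethyl vinyl ether, t-BuLi, THF, −78 to 0 °C; CeCl3, −78 °C; then 8; 0.5 M HCl, THF, 0 °C
Reagents that add atoms: ethyl vinyl ether (as 1-ethoxyvinyllithium), C=COCC; water, O
Why: 1,2-Addition of an acyl-anion equivalent (the organocerium reagent from 1-ethoxyvinyllithium) should occur on the carbonyl face anti to the neighbouring C6 silyloxy group (Felkin–Anh and steric control), which sets C8 as S with its hydroxyl cis to O6, and mild acid hydrolysis of the enol ether then unmasks the acetyl group.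

Step 7
Reactants: 10 1-[(1S,5R)-5-(TBSO)-2-[(TBSO)methyl]-1-hydroxy-3-[(E)-pent-3-en-1-yn-1-yl]cyclopent-2-en-1-yl]ethan-1-one
Product: 12 (5R,6R)-5-(TBSO)-2-[(TBSO)methyl]-6-hydroxy-6-methyl-3-[(E)-pent-3-en-1-yn-1-yl]cyclohex-2-en-1-one, via aluminium alkoxide 11 (not isolated)
Conditions: Al(OtBu)3, toluene, 80 °C; then H2O
Reagents that add atoms: none
Why: α-Ketol (acyloin) rearrangement with ring enlargement: ligand exchange gives the di-tert-butoxyaluminium alkoxide 11, in which aluminium binds O8 and the acetyl oxygen in a five-membered chelate (C–O and C=O syn-periplanar), and the C8–C6 bond, held perpendicular to the acetyl plane, shifts suprafacially from C8 to the acetyl carbon (future C7) while C8 becomes the ketone. The closest known reaction type is the Lewis-acid-mediated enlargement of 1-acylcycloalkanols to 2-hydroxy-2-alkylcycloalkanones, as in the D-homoannulation of 17-hydroxy-20-oxo steroids. No ring is closed by cyclisation: the carbocycle C4a–C5–C6–C7–C8–C8a arises from the five-membered ring by 1,2-shift of a ring bond, which inserts the acetyl carbon between C8 and C6. C6 migrates with retention, and the chelate decides which face of the acetyl group it reaches, so the new C7 hydroxyl should emerge on the side that the C8 oxygen occupied, cis to the C6 silyloxy group, which turns (8S) into (7R) by chirality transfer. The step needs C6 and not the alkenyl carbon C8a to migrate: the shift is reversible, only C6 migration places the new ketone in conjugation with the C8a=C4a enyne (the thermodynamic sink), and the silyloxy donor on C6 raises its migratory aptitude while its silyl cap blocks retro-aldol cleavage.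

Step 8
Reactants: 12 (5R,6R)-5-(TBSO)-2-[(TBSO)methyl]-6-hydroxy-6-methyl-3-[(E)-pent-3-en-1-yn-1-yl]cyclohex-2-en-1-one
Product: 13 (5R,6R)-5-(TBSO)-2-[(TBSO)methyl]-6-hydroxy-6-methyl-3-{[(2R,3R)-3-methyloxiran-2-yl]ethynyl}cyclohex-2-en-1-one
Conditions: Shi ketone (D-fructose-derived, 30 mol %), Oxone (KHSO5), K2CO3, Bu4NHSO4, MeCN/dimethoxymethane/aq. borate buffer (pH 10.5), 0 °C
Reagents that add atoms: Oxone (potassium peroxymonosulfate), [K+].[O-]S(=O)(=O)OO
Why: Shi asymmetric epoxidation, in which the chiral dioxirane should attack only the propenyl alkene (the enone alkene is electron-poor and tetrasubstituted, the alkyne is inert) through the spiro transition state that gives (R,R)-epoxides from trans-alkenes, so both epoxide centres are set by reagent control.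

Step 9
Reactants: 13 (5R,6R)-5-(TBSO)-2-[(TBSO)methyl]-6-hydroxy-6-methyl-3-{[(2R,3R)-3-methyloxiran-2-yl]ethynyl}cyclohex-2-en-1-one
Product: 15 (6R,7R)-6,7-dihydroxy-7-methyl-3-[(2S,3R)-3-methyloxiran-2-yl]-6,7-dihydro-1H-isochromen-8(5H)-one, via triol 14 (not isolated)
Conditions: TBAF, THF, 0 °C to rt
Reagents that add atoms: none
Why: Fluoride should cleave both silyl ethers, and the freed primary alkoxide on C1 should add to C3, the δ-terminus of the ynenone, in a 6-endo-dig oxa-Michael addition that closes the pyran ring as a doubly vinylogous ester without touching any stereocentre.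

Step 10
Reactants: 16 2,4-dihydroxy-6-methylbenzoic acid (orsellinic acid)
Product: 17 tert-butyldimethylsilyl 2,4-bis(TBSO)-6-methylbenzoate
Conditions: TBSCl, imidazole, DMF, rt
Reagents that add atoms: tert-butyldimethylsilyl chloride, CC(C)(C)[Si](C)(C)Cl
Why: Exhaustive silylation should cap both phenols and the acid in one operation, the silyl ester serving as the handle for step 11.

Step 11
Reactants: 17 tert-butyldimethylsilyl 2,4-bis(TBSO)-6-methylbenzoate
Product: 18 2,4-bis(TBSO)-6-methylbenzoyl chloride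
Conditions: (COCl)2, DMF (cat.), CH2Cl2, 0 °C to rt
Reagents that add atoms: oxalyl chloride, O=C(Cl)C(=O)Cl
Why: Vilsmeier-type chlorination of a silyl ester should give the acid chloride under neutral conditions, with loss of the silyl group from the carboxylate only, so the aryl silyl ethers stay in place.

Step 12
Reactants: 15 (6R,7R)-6,7-dihydroxy-7-methyl-3-[(2S,3R)-3-methyloxiran-2-yl]-6,7-dihydro-1H-isochromen-8(5H)-one; 18 2,4-bis(TBSO)-6-methylbenzoyl chloride
Product: 19 (6R,7R)-7-hydroxy-7-methyl-3-[(2S,3R)-3-methyloxiran-2-yl]-8-oxo-5,6,7,8-tetrahydro-1H-isochromen-6-yl 2,4-bis(TBSO)-6-methylbenzoate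
Conditions: DMAP, Et3N, CH2Cl2, 0 °C to rt
Reagents that add atoms: none
Why: DMAP-catalysed acylation through the acylpyridinium ion should take place at the secondary C6 hydroxyl only, the tertiary C7 hydroxyl being too hindered, and with retention at C6 because the C6–O bond is not broken.

Step 13
Reactants: 19 (6R,7R)-7-hydroxy-7-methyl-3-[(2S,3R)-3-methyloxiran-2-yl]-8-oxo-5,6,7,8-tetrahydro-1H-isochromen-6-yl 2,4-bis(TBSO)-6-methylbenzoate
Product: 20 (6R,7R)-7-hydroxy-7-methyl-3-[(2S,3R)-3-methyloxiran-2-yl]-8-oxo-5,6,7,8-tetrahydro-1H-isochromen-6-yl 2,4-dihydroxy-6-methylbenzoate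
Conditions: TBAF, AcOH, THF, 0 °C
Reagents that add atoms: none
Why: Buffered fluoride desilylation should cleave the two labile aryl silyl ethers while the epoxide, the ester and the dienol ether are left intact.

Compound list
1 | (E)-but-2-enal (crotonaldehyde) | C/C=C/C=O | starting material
2 | (3E)-1,1-dibromopenta-1,3-diene | C/C=C/C=C(Br)Br | intermediate
3 | (R)-4-[(tert-butyldimethylsilyl)oxy]cyclopent-2-en-1-one | O=C1C=C[C@H](O[Si](C)(C)C(C)(C)C)C1 | starting material
4 | (R)-4-(TBSO)-2-(hydroxymethyl)cyclopent-2-en-1-one | O=C1C(CO)=C[C@H](O[Si](C)(C)C(C)(C)C)C1 | intermediate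
5 | (R)-4-(TBSO)-2-[(TBSO)methyl]cyclopent-2-en-1-one | O=C1C(CO[Si](C)(C)C(C)(C)C)=C[C@H](O[Si](C)(C)C(C)(C)C)C1 | intermediate
6 | lithium (E)-pent-3-en-1-yn-1-ide | [Li]C#C/C=C/C | intermediate
7 | (1RS,4R)-4-(TBSO)-2-[(TBSO)methyl]-1-[(E)-pent-3-en-1-yn-1-yl]cyclopent-2-en-1-ol (both C1 epimers) | C/C=C/C#CC1(O)C[C@@H](O[Si](C)(C)C(C)(C)C)C=C1CO[Si](C)(C)C(C)(C)C | intermediate
8 | (R)-5-(TBSO)-2-[(TBSO)methyl]-3-[(E)-pent-3-en-1-yn-1-yl]cyclopent-2-en-1-one | O=C1[C@H](O[Si](C)(C)C(C)(C)C)CC(C#C/C=C/C)=C1CO[Si](C)(C)C(C)(C)C | intermediate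
9 | (1S,5R)-5-(TBSO)-2-[(TBSO)methyl]-1-(1-ethoxyethenyl)-3-[(E)-pent-3-en-1-yn-1-yl]cyclopent-2-en-1-ol | C=C(OCC)[C@@]1(O)[C@H](O[Si](C)(C)C(C)(C)C)CC(C#C/C=C/C)=C1CO[Si](C)(C)C(C)(C)C | intermediate
10 | 1-[(1S,5R)-5-(TBSO)-2-[(TBSO)methyl]-1-hydroxy-3-[(E)-pent-3-en-1-yn-1-yl]cyclopent-2-en-1-yl]ethan-1-one (hydroxyl cis to the 5-silyloxy group) | CC(=O)[C@@]1(O)[C@H](O[Si](C)(C)C(C)(C)C)CC(C#C/C=C/C)=C1CO[Si](C)(C)C(C)(C)C | intermediate
11 | di-tert-butoxyaluminium alkoxide of 10 (aluminium on the tertiary oxygen, chelated by the acetyl oxygen) | CC(=O)[C@@]1(O[Al](OC(C)(C)C)OC(C)(C)C)[C@H](O[Si](C)(C)C(C)(C)C)CC(C#C/C=C/C)=C1CO[Si](C)(C)C(C)(C)C | intermediate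
12 | (5R,6R)-5-(TBSO)-2-[(TBSO)methyl]-6-hydroxy-6-methyl-3-[(E)-pent-3-en-1-yn-1-yl]cyclohex-2-en-1-one | C[C@]1(O)C(=O)C(CO[Si](C)(C)C(C)(C)C)=C(C#C/C=C/C)C[C@H]1O[Si](C)(C)C(C)(C)C | intermediate
13 | (5R,6R)-5-(TBSO)-2-[(TBSO)methyl]-6-hydroxy-6-methyl-3-{[(2R,3R)-3-methyloxiran-2-yl]ethynyl}cyclohex-2-en-1-one | C[C@]1(O)C(=O)C(CO[Si](C)(C)C(C)(C)C)=C(C#C[C@H]2O[C@@H]2C)C[C@H]1O[Si](C)(C)C(C)(C)C | intermediate
14 | (5R,6R)-5,6-dihydroxy-2-(hydroxymethyl)-6-methyl-3-{[(2R,3R)-3-methyloxiran-2-yl]ethynyl}cyclohex-2-en-1-one | C[C@]1(O)C(=O)C(CO)=C(C#C[C@H]2O[C@@H]2C)C[C@H]1O | intermediate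
15 | (6R,7R)-6,7-dihydroxy-7-methyl-3-[(2S,3R)-3-methyloxiran-2-yl]-6,7-dihydro-1H-isochromen-8(5H)-one | O[C@@H]1CC2=C(COC([C@H]3O[C@@H]3C)=C2)C(=O)[C@]1(C)O | intermediate
16 | 2,4-dihydroxy-6-methylbenzoic acid (orsellinic acid) | Cc1cc(O)cc(O)c1C(=O)O | starting material
17 | tert-butyldimethylsilyl 2,4-bis(TBSO)-6-methylbenzoate | Cc1cc(O[Si](C)(C)C(C)(C)C)cc(O[Si](C)(C)C(C)(C)C)c1C(=O)O[Si](C)(C)C(C)(C)C | intermediate
18 | 2,4-bis(TBSO)-6-methylbenzoyl chloride | Cc1cc(O[Si](C)(C)C(C)(C)C)cc(O[Si](C)(C)C(C)(C)C)c1C(Cl)=O | intermediate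
19 | (6R,7R)-7-hydroxy-7-methyl-3-[(2S,3R)-3-methyloxiran-2-yl]-8-oxo-5,6,7,8-tetrahydro-1H-isochromen-6-yl 2,4-bis(TBSO)-6-methylbenzoate | Cc1cc(O[Si](C)(C)C(C)(C)C)cc(O[Si](C)(C)C(C)(C)C)c1C(=O)O[C@@H]1CC2=C(COC([C@H]3O[C@@H]3C)=C2)C(=O)[C@]1(C)O | intermediate
20 | (6R,7R)-7-hydroxy-7-methyl-3-[(2S,3R)-3-methyloxiran-2-yl]-8-oxo-5,6,7,8-tetrahydro-1H-isochromen-6-yl 2,4-dihydroxy-6-methylbenzoate (CNP0323247.1) | Cc1cc(O)cc(O)c1C(=O)O[C@@H]1CC2=C(COC([C@H]3O[C@@H]3C)=C2)C(=O)[C@]1(C)O | target

Total step count: 13.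
Longest linear sequence: 10 steps (steps 2 to 9, 12 and 13, from compound 3).

Steps most likely to fail

1. Step 7. The alkenyl carbon C8a may migrate in competition with C6, the reversible shift may stall short of completion, or part of the material may react through an open, non-chelated transition state and erode the C7 configuration. The fallback sets out from 10 and comes back to the route at 15; it makes the equilibrium irreversible by trapping the ring-enlarged enone.
   - Shi epoxidation of 10 under the conditions of step 8 should give the epoxy ketol 1-[(1S,5R)-5-(TBSO)-2-[(TBSO)methyl]-1-hydroxy-3-{[(2R,3R)-3-methyloxiran-2-yl]ethynyl}cyclopent-2-en-1-yl]ethan-1-one F1.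
   - NH4F in MeOH at rt should then cleave only the primary silyl ether and give the hydroxymethyl ketol 1-[(1S,5R)-5-(TBSO)-1-hydroxy-2-(hydroxymethyl)-3-{[(2R,3R)-3-methyloxiran-2-yl]ethynyl}cyclopent-2-en-1-yl]ethan-1-one F2.
   - Al(OtBu)3 in toluene, at the lowest temperature that sustains the shift, should again bring about the chelated 1,2-shift. Now only the ring-enlarged enone offers an activated ynenone to the free C1 hydroxyl, so 6-endo oxa-Michael closure should drain it from the equilibrium as the bicyclic silyl ether (6R,7R)-6-(TBSO)-7-hydroxy-7-methyl-3-[(2S,3R)-3-methyloxiran-2-yl]-6,7-dihydro-1H-isochromen-8(5H)-one F3.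
   - TBAF in THF should free O6 and give 15, so steps 8 and 9 are absorbed.

2. Step 9. Under basic fluoride the freed C6 hydroxyl may trigger retro-aldol cleavage of the C6–C7 bond, or the alkoxide may close in the 5-exo-dig sense at C4. The fallback sets out from 13 and comes back at 15; it separates deprotection from ring closure. Buffered fluoride (TBAF/AcOH, THF, rt) should give the triol 14, which is now isolated. The pyran is then closed without any alkoxide, by carbophilic activation of the alkyne with a catalytic amount of PdCl2(MeCN)2 (divalent palladium) in THF at rt: anti-oxypalladation at the electron-poor C3, then protodepalladation. This fallback makes no compound outside the list.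

3. Step 12. Acyl transfer between the neopentyl-type C6 hydroxyl and the 2,6-disubstituted aroyl chloride may be slow, which leaves time for chloride opening of the alkenyl epoxide or for acylation at O7. The fallback sets out from 15 and comes back at 19; it activates the nucleophile and not the acyl donor. Bu2SnO in MeOH (reflux, then evaporation) should convert the cis-diol into the dibutylstannylene acetal of 15 (2,2-dibutyl-1,3,2-dioxastannolane spanning O6 and O7) F4. Its less hindered secondary oxygen should be acylated by 18 in CH2Cl2 at rt without amine base, and aqueous work-up should give 19.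

Further compounds
F1 | step 7 | 1-[(1S,5R)-5-(TBSO)-2-[(TBSO)methyl]-1-hydroxy-3-{[(2R,3R)-3-methyloxiran-2-yl]ethynyl}cyclopent-2-en-1-yl]ethan-1-one | CC(=O)[C@@]1(O)[C@H](O[Si](C)(C)C(C)(C)C)CC(C#C[C@H]2O[C@@H]2C)=C1CO[Si](C)(C)C(C)(C)C
F2 | step 7 | 1-[(1S,5R)-5-(TBSO)-1-hydroxy-2-(hydroxymethyl)-3-{[(2R,3R)-3-methyloxiran-2-yl]ethynyl}cyclopent-2-en-1-yl]ethan-1-one | CC(=O)[C@@]1(O)[C@H](O[Si](C)(C)C(C)(C)C)CC(C#C[C@H]2O[C@@H]2C)=C1CO
F3 | step 7 | (6R,7R)-6-(TBSO)-7-hydroxy-7-methyl-3-[(2S,3R)-3-methyloxiran-2-yl]-6,7-dihydro-1H-isochromen-8(5H)-one | CC(C)(C)[Si](C)(C)O[C@@H]1CC2=C(COC([C@H]3O[C@@H]3C)=C2)C(=O)[C@]1(C)O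
F0 | step 9 | none | none
F4 | step 12 | dibutylstannylene acetal of 15 (2,2-dibutyl-1,3,2-dioxastannolane spanning O6 and O7) | CCCC[Sn]1(CCCC)O[C@@H]2CC3=C(COC([C@H]4O[C@@H]4C)=C3)C(=O)[C@]2(C)O1
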